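The route rests on reading C3 of the lactone ring B (the carbon holding O2 and CO2Me) as the carbonyl carbon of methyl glyoxylate and C4 as the benzylic γ-carbon of an arylidene succinate. Because the side-chain carboxyl stands on the same side of Cα=Cβ as C4, O2 can first be held by that carboxyl in a six-membered lactone. A single asymmetric oxa-[4+2] reaction of a silyl ketene acetal diene with methyl glyoxylate makes C3–C4, closes that dihydropyranone, sets both stereocentres and the alkene geometry, and keeps the future acid distinct from the methyl esters. The diene is the aryl-out trimethylsilyl ketene acetal of a Z-arylidene succinate bearing benzyl-protected ring A and a tert-butyl ester.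

Key step: step 8

Remarks on the chemistry (assumptions and design points, valid for all steps)

- Locants C1, O2, C3, C4, C4a–C8a, Cα and Cβ refer to the target. Ring A is the benzene ring and ring B the lactone ring. The target is (3S,4R), 3,4-trans, with an E side-chain alkene (acid carbon cis to C4).
- Relative configuration of the relay lactone: when O2 moves from the Cβ carboxyl to C1, the aryl carbon C4a and Cα exchange the roles of ring member and substituent at C4. The 3,4-trans arrangement of ring B therefore corresponds to a cis arrangement of aryl and CO2Me on the dihydropyranone, not a trans one. The relay lactone must be the (2S,3R)-cis compound 15. With the aryl-out diene this requires the glyoxylate ester to lie endo; an exo approach would give the 2,3-trans lactone and, after the acyl shift, the 3,4-cis epimer.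
- Precursor design:
  - The tert-butyl ester is fitted before the formyl group, so the aldehyde is never a hydroxyphthalide.
  - A hindered magnesium amide is used for the ortho-metalation, because alkyllithiums attack ArOCH2Ph groups.
  - The Z alkene (aryl-out diene) is made directly by olefination, so no photostationary mixture has to be separated.
  - The ketene acetal is made with in situ silylation and used crude.
- Assumption: the (S,S) ligand, 2,2'-(propane-2,2-diyl)bis[(4S)-4-tert-butyl-4,5-dihydro-1,3-oxazole], is chosen on the usual square-planar chelate model (si-face attack on glyoxylate). Should the opposite facial sense be found, the (R,R) ligand would be used.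
- Methyl glyoxylate is used monomeric, freshly distilled from P2O5.

Route

Step 1
Reactants: 1 2,4,5-trihydroxybenzoic acid
Product: 2 benzyl 2,4,5-tris(benzyloxy)benzoate
Conditions: BnBr (4.5 equiv), K2CO3, DMF, 60 °C, argon
Reagents that add atoms: benzyl bromide, BrCc1ccccc1
Why: Williamson ether synthesis with concurrent carboxylate O-alkylation; exhaustive benzylation leaves no regiochemical question, and exclusion of air protects the hydroxyquinol from oxidation.

Step 2
Reactants: 2 benzyl 2,4,5-tris(benzyloxy)benzoate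
Product: 3 2,4,5-tris(benzyloxy)benzoic acid
Conditions: KOH, THF/MeOH/H2O, 60 °C; then aq. HCl
Reagents that add atoms: potassium hydroxide, [K+].[OH-]
Why: Ester saponification; hydroxide cleaves only the benzyl ester, aryl benzyl ethers being inert to aqueous base.

Step 3
Reactants: 3 2,4,5-tris(benzyloxy)benzoic acid
Product: 4 tert-butyl 2,4,5-tris(benzyloxy)benzoate
Conditions: Me2NCH(OtBu)2, toluene, 80 °C
Reagents that add atoms: N,N-dimethylformamide di-tert-butyl acetal, CN(C)C(OC(C)(C)C)OC(C)(C)C
Why: Carboxylic acid O-alkylation by an amide acetal (tert-butyl transfer within the carboxylate/formamidinium ion pair) under neutral conditions that spare the benzyl ethers.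

Step 4
Reactants: 4 tert-butyl 2,4,5-tris(benzyloxy)benzoate
Product: 6 tert-butyl 3,4,6-tris(benzyloxy)-2-formylbenzoate, via arylmagnesium amide 5 (not isolated)
Conditions: Mg(TMP)2·2LiCl (TMP = 2,2,6,6-tetramethylpiperidin-1-yl), THF, 0 °C to rt; DMF, −20 °C to rt; aq. NH4Cl
Reagents that add atoms: N,N-dimethylformamide, CN(C)C=O
Why: Directed ortho-metalation with a hindered magnesium amide, then formylation; the ester directs magnesiation to its only free ortho position, which the neighbouring benzyloxy group also activates, and the amide base neither deprotonates the benzylic CH2 groups nor adds to the tert-butyl ester.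

Step 5
Reactants: 7 methyl 2-[bis(2,2,2-trifluoroethoxy)phosphoryl]acetate; 8 methyl bromoacetate
Product: 9 dimethyl 2-[bis(2,2,2-trifluoroethoxy)phosphoryl]butanedioate (racemic)
Conditions: NaH, THF, 0 °C; then 8, 0 °C to rt (7 in slight excess)
Reagents that add atoms: none
Why: C-alkylation of the stabilised sodium phosphonoacetate by a reactive α-bromo ester (SN2); the small excess of 7 limits dialkylation.

Step 6
Reactants: 6 tert-butyl 3,4,6-tris(benzyloxy)-2-formylbenzoate; 9 dimethyl 2-[bis(2,2,2-trifluoroethoxy)phosphoryl]butanedioate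
Product: 10 dimethyl (2Z)-2-{[2,3,5-tris(benzyloxy)-6-(tert-butoxycarbonyl)phenyl]methylidene}butanedioate
Conditions: KN(SiMe3)2, 18-crown-6, THF, −78 °C
Reagents that add atoms: none
Why: Still–Gennari variant of the Horner–Wadsworth–Emmons olefination; the kinetic adduct of the trifluoroethyl phosphonate eliminates at once, placing the aryl group cis to the ester on the former phosphonate carbon (Z) and outrunning attack of the intermediate alkoxide on the tert-butyl ester.

Step 7
Reactants: 10 dimethyl (2Z)-2-{[2,3,5-tris(benzyloxy)-6-(tert-butoxycarbonyl)phenyl]methylidene}butanedioate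
Product: 12 methyl (2Z)-3-[2,3,5-tris(benzyloxy)-6-(tert-butoxycarbonyl)phenyl]-2-[2-methoxy-2-(trimethylsilyloxy)ethenyl]prop-2-enoate (aryl trans to the ketene acetal arm; ketene acetal geometry immaterial), via lithium dienolate 11 (not isolated)
Conditions: Me3SiCl, THF, −78 °C, then LiN(iPr)2 added slowly (in situ quench); evaporate, pentane, filter under argon, use crude
Reagents that add atoms: chlorotrimethylsilane, C[Si](C)(C)Cl
Why: Kinetic ester enolisation with immediate O-silylation; the CH2 group is the only acidic site, the short-lived dienolate keeps the Z arylidene geometry, and with the aryl group trans to the CH2 carbon no Dieckmann closure onto the aryl ester is possible.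

Step 8
Reactants: 12 methyl (2Z)-3-[2,3,5-tris(benzyloxy)-6-(tert-butoxycarbonyl)phenyl]-2-[2-methoxy-2-(trimethylsilyloxy)ethenyl]prop-2-enoate; 13 methyl glyoxylate
Product: 15 dimethyl (2S,3R)-3-[2,3,5-tris(benzyloxy)-6-(tert-butoxycarbonyl)phenyl]-6-oxo-3,6-dihydro-2H-pyran-2,4-dicarboxylate (2,3-cis), via cyclic ortho ester 14 (not isolated)
Conditions: Cu(OTf)2 (10 mol %), (S,S)-tBu-box (11 mol %), 4 Å MS, CH2Cl2, −78 to −40 °C; then TFA (cat.), 0 °C
Reagents that add atoms: none
Why: Methyl glyoxylate is held on divalent copper as a five-membered chelate through both carbonyl oxygens, and diene 12, which prefers the s-cis form because only hydrogen points inward at its benzylic terminus while the ester on the central carbon destabilises the s-trans form, attacks the aldehyde carbon with that benzylic γ-carbon to form C3–C4; the closest known reaction type is the hetero-Diels–Alder (vinylogous Mukaiyama aldol) reaction of 1-alkoxy-1-silyloxy dienes with glyoxylates on copper bis(oxazoline) catalysts. The six-membered ring closes when the aldehyde oxygen bonds to the ketene acetal carbon, either within a concerted asynchronous [4+2] event or, after a stepwise aldol, by 6-exo-trig attack, and ortho ester 14 then loses Me3SiOMe on the acidic quench to give the lactone. The glyoxylate carbon (future C3, S) is controlled by the C2-symmetric ligand, whose tert-butyl group covers the re face of the chelated aldehyde so that the diene adds to the si face. The benzylic carbon (future C4, R) is controlled by the relative orientation of the partners: with the aryl group outside on the diene terminus, the glyoxylate ester must lie endo, over the diene, to place aryl and ester cis. The step therefore needs endo selectivity, which the substrate should favour because the chelate then rests over the small C–H edge of the diene, whereas an exo arrangement would press it against the oxygen substituent that necessarily occupies the inside position of the ketene acetal carbon; this preference has to be confirmed by experiment. The ring also locks the future acid carbon cis to C4 across Cα=Cβ and masks it differently from the two methyl esters.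

Step 9
Reactants: 15 dimethyl (2S,3R)-3-[2,3,5-tris(benzyloxy)-6-(tert-butoxycarbonyl)phenyl]-6-oxo-3,6-dihydro-2H-pyran-2,4-dicarboxylate
Product: 16 3,4,6-tris(benzyloxy)-2-[(2S,3R)-2,4-bis(methoxycarbonyl)-6-oxo-3,6-dihydro-2H-pyran-3-yl]benzoic acid
Conditions: TFA/CH2Cl2 (1:4), 0 °C to rt
Reagents that add atoms: none
Why: Acidolysis of the tert-butyl ester with loss of 2-methylpropene; the lactone, the methyl esters and the aryl benzyl ethers tolerate brief exposure to trifluoroacetic acid.

Step 10
Reactants: 16 3,4,6-tris(benzyloxy)-2-[(2S,3R)-2,4-bis(methoxycarbonyl)-6-oxo-3,6-dihydro-2H-pyran-3-yl]benzoic acid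
Product: 17 pentafluorophenyl 3,4,6-tris(benzyloxy)-2-[(2S,3R)-2,4-bis(methoxycarbonyl)-6-oxo-3,6-dihydro-2H-pyran-3-yl]benzoate
Conditions: C6F5OC(O)CF3, pyridine, CH2Cl2, 0 °C to rt
Reagents that add atoms: pentafluorophenyl trifluoroacetate, O=C(Oc1c(F)c(F)c(F)c(F)c1F)C(F)(F)F
Why: Active ester formation through the mixed trifluoroacetic anhydride; the electron-rich, doubly ortho-substituted aroyl group is transferred to pentafluorophenoxide through an acylium-like transition state, and the resulting hindered active ester is shielded from intermolecular nucleophiles.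

Step 11
Reactants: 17 pentafluorophenyl 3,4,6-tris(benzyloxy)-2-[(2S,3R)-2,4-bis(methoxycarbonyl)-6-oxo-3,6-dihydro-2H-pyran-3-yl]benzoate
Product: 19 (2E)-3-[(3S,4R)-5,6,8-tris(benzyloxy)-3-(methoxycarbonyl)-1-oxo-3,4-dihydro-1H-isochromen-4-yl]-4-methoxy-4-oxobut-2-enoic acid, via seco hydroxy acid 18 (not isolated)
Conditions: THF/aq. NaH2PO4–Na2HPO4 buffer (pH 8), rt; then dilute HCl to pH 3
Reagents that add atoms: water, O
Why: Chemoselective lactone hydrolysis followed by lactonisation onto an active ester; the δ-lactone (an ester locked in its reactive conformation and derived from the acidic hydroxyl of an α-hydroxy ester) should open at pH 8 much faster than the methyl esters or the hindered aryl ester, and the freed C3 hydroxyl, which cannot re-acylate on a carboxylate, closes ring B by 6-exo-trig attack on the pentafluorophenyl ester with no bond to C3 or C4 broken, so both centres are retained.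

Step 12
Reactants: 19 (2E)-3-[(3S,4R)-5,6,8-tris(benzyloxy)-3-(methoxycarbonyl)-1-oxo-3,4-dihydro-1H-isochromen-4-yl]-4-methoxy-4-oxobut-2-enoic acid
Product: 20 (2E)-4-methoxy-4-oxo-3-[(3S,4R)-5,6,8-trihydroxy-3-(methoxycarbonyl)-1-oxo-3,4-dihydro-1H-isochromen-4-yl]but-2-enoic acid (target)
Conditions: BCl3, C6HMe5, CH2Cl2, −78 to −40 °C; then H2O/THF
Reagents that add atoms: none
Why: Lewis acid debenzylation of aryl benzyl ethers with pentamethylbenzene as a non-coordinating benzyl cation scavenger; at low temperature the methyl esters, the lactone and the electron-poor alkene are untouched, whereas hydrogenolysis would risk reducing the alkene.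

Compound list

1 | 2,4,5-trihydroxybenzoic acid | OC(=O)c1cc(O)c(O)cc1O | starting material
2 | benzyl 2,4,5-tris(benzyloxy)benzoate | O=C(OCc1ccccc1)c1cc(OCc2ccccc2)c(OCc2ccccc2)cc1OCc1ccccc1 | intermediate
3 | 2,4,5-tris(benzyloxy)benzoic acid | OC(=O)c1cc(OCc2ccccc2)c(OCc2ccccc2)cc1OCc1ccccc1 | intermediate
4 | tert-butyl 2,4,5-tris(benzyloxy)benzoate | CC(C)(C)OC(=O)c1cc(OCc2ccccc2)c(OCc2ccccc2)cc1OCc1ccccc1 | intermediate
5 | [3,4,6-tris(benzyloxy)-2-(tert-butoxycarbonyl)phenyl]magnesium 2,2,6,6-tetramethylpiperidide (arylmagnesium amide) | CC(C)(C)OC(=O)c1c([Mg]N2C(C)(C)CCCC2(C)C)c(OCc2ccccc2)c(OCc2ccccc2)cc1OCc1ccccc1 | intermediate (not isolated)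
6 | tert-butyl 3,4,6-tris(benzyloxy)-2-formylbenzoate | CC(C)(C)OC(=O)c1c(C=O)c(OCc2ccccc2)c(OCc2ccccc2)cc1OCc1ccccc1 | intermediate
7 | methyl 2-[bis(2,2,2-trifluoroethoxy)phosphoryl]acetate | COC(=O)CP(=O)(OCC(F)(F)F)OCC(F)(F)F | starting material
8 | methyl bromoacetate | COC(=O)CBr | starting material
9 | dimethyl 2-[bis(2,2,2-trifluoroethoxy)phosphoryl]butanedioate (racemic) | COC(=O)CC(C(=O)OC)P(=O)(OCC(F)(F)F)OCC(F)(F)F | intermediate
10 | dimethyl (2Z)-2-{[2,3,5-tris(benzyloxy)-6-(tert-butoxycarbonyl)phenyl]methylidene}butanedioate | COC(=O)C/C(C(=O)OC)=C/c1c(OCc2ccccc2)c(OCc2ccccc2)cc(OCc2ccccc2)c1C(=O)OC(C)(C)C | intermediate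
11 | lithium dienolate of 10 (aryl trans to the enolate arm) | COC(=O)C(=C\c1c(OCc2ccccc2)c(OCc2ccccc2)cc(OCc2ccccc2)c1C(=O)OC(C)(C)C)/C=C(OC)O[Li] | intermediate (not isolated)
12 | methyl (2Z)-3-[2,3,5-tris(benzyloxy)-6-(tert-butoxycarbonyl)phenyl]-2-[2-methoxy-2-(trimethylsilyloxy)ethenyl]prop-2-enoate | COC(=O)C(=C\c1c(OCc2ccccc2)c(OCc2ccccc2)cc(OCc2ccccc2)c1C(=O)OC(C)(C)C)/C=C(OC)O[Si](C)(C)C | intermediate
13 | methyl glyoxylate | COC(=O)C=O | starting material
14 | dimethyl (2S,3R)-3-[2,3,5-tris(benzyloxy)-6-(tert-butoxycarbonyl)phenyl]-6-methoxy-6-(trimethylsilyloxy)-3,6-dihydro-2H-pyran-2,4-dicarboxylate (cyclic ortho ester, C6 undefined) | COC(=O)C1=CC(OC)(O[Si](C)(C)C)O[C@H](C(=O)OC)[C@@H]1c1c(OCc2ccccc2)c(OCc2ccccc2)cc(OCc2ccccc2)c1C(=O)OC(C)(C)C | intermediate (not isolated)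
15 | dimethyl (2S,3R)-3-[2,3,5-tris(benzyloxy)-6-(tert-butoxycarbonyl)phenyl]-6-oxo-3,6-dihydro-2H-pyran-2,4-dicarboxylate (2,3-cis) | COC(=O)C1=CC(=O)O[C@H](C(=O)OC)[C@@H]1c1c(OCc2ccccc2)c(OCc2ccccc2)cc(OCc2ccccc2)c1C(=O)OC(C)(C)C | intermediate
16 | 3,4,6-tris(benzyloxy)-2-[(2S,3R)-2,4-bis(methoxycarbonyl)-6-oxo-3,6-dihydro-2H-pyran-3-yl]benzoic acid | COC(=O)C1=CC(=O)O[C@H](C(=O)OC)[C@@H]1c1c(OCc2ccccc2)c(OCc2ccccc2)cc(OCc2ccccc2)c1C(=O)O | intermediate
17 | pentafluorophenyl 3,4,6-tris(benzyloxy)-2-[(2S,3R)-2,4-bis(methoxycarbonyl)-6-oxo-3,6-dihydro-2H-pyran-3-yl]benzoate | COC(=O)C1=CC(=O)O[C@H](C(=O)OC)[C@@H]1c1c(OCc2ccccc2)c(OCc2ccccc2)cc(OCc2ccccc2)c1C(=O)Oc1c(F)c(F)c(F)c(F)c1F | intermediate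
18 | (2E)-3-[(1R,2S)-1-{2,3,5-tris(benzyloxy)-6-[(pentafluorophenoxy)carbonyl]phenyl}-2-hydroxy-3-methoxy-3-oxopropyl]-4-methoxy-4-oxobut-2-enoic acid (seco hydroxy acid) | COC(=O)/C(=C/C(=O)O)[C@@H](c1c(OCc2ccccc2)c(OCc2ccccc2)cc(OCc2ccccc2)c1C(=O)Oc1c(F)c(F)c(F)c(F)c1F)[C@H](O)C(=O)OC | intermediate (not isolated)
19 | (2E)-3-[(3S,4R)-5,6,8-tris(benzyloxy)-3-(methoxycarbonyl)-1-oxo-3,4-dihydro-1H-isochromen-4-yl]-4-methoxy-4-oxobut-2-enoic acid | COC(=O)/C(=C/C(=O)O)[C@H]1c2c(OCc3ccccc3)c(OCc3ccccc3)cc(OCc3ccccc3)c2C(=O)O[C@@H]1C(=O)OC | intermediate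
20 | (2E)-4-methoxy-4-oxo-3-[(3S,4R)-5,6,8-trihydroxy-3-(methoxycarbonyl)-1-oxo-3,4-dihydro-1H-isochromen-4-yl]but-2-enoic acid | COC(=O)/C(=C/C(=O)O)[C@H]1c2c(O)c(O)cc(O)c2C(=O)O[C@@H]1C(=O)OC | target

Total step count: 12. Longest linear sequence: 11 steps (steps 1–4 and 6–12; step 5 prepares the olefination reagent).

Steps most likely to fail

1. Step 8. Endo control may be lost: the chelated glyoxylate may add with its ester exo, or through an open aldol transition state, so that the relative configuration of the two new centres is inverted. Slow bond formation at the benzylic carbon, which is flanked by a doubly ortho-substituted ring, would also give time for protodesilylation of the diene. The fallback sets out from 12 and 13 and keeps the exo preference but corrects the glyoxylate centre afterwards. With Cu(OTf)2 and the (R,R)-tBu-box ligand, the exo pathway should give, via the epimeric cyclic ortho ester F1, the 2,3-trans lactone F2 (2R,3R), in which the aryl-bearing carbon already has the configuration of C4. Treatment as in steps 9 to 11 should then give the acid F3, the pentafluorophenyl ester F4 and, via the seco hydroxy acid F5, the 3,4-cis dihydroisocoumarin acid F6. Epimerisation of C3, which is α to its methyl ester, with DBU in MeCN at rt under thermodynamic control should favour the trans arrangement (both substituents pseudoaxial beside the peri benzyloxy group), while the carboxylate protects C4–H from deprotonation. The fallback comes back to the route at 19.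

2. Step 11. Hydrolysis of the pentafluorophenyl ester, or base-induced β-elimination across C3–C4, may outrun opening of the dihydropyranone, and a seco acid that has not yet cyclised would close back to the dihydropyranone on acidification. The fallback sets out from 16 and moves the oxygen under thermodynamic instead of kinetic control. Debenzylation with BCl3 and C6HMe5 as in step 12 should give the trihydroxy lactone acid F7. Acid-catalysed translactonisation (dilute HCl, aqueous dioxane, 40 °C) should then shift O2 from the side-chain carboxyl to C1, because the ring B lactone is chelated by the C8 hydroxyl as in 8-hydroxy-3,4-dihydroisocoumarins. The fallback comes back to the route at 20.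

3. Step 6. Z selectivity may erode, or the α-branched phosphonate anion may add sluggishly to the doubly ortho-substituted aldehyde. The fallback sets out from 6 and separates bond formation from geometry control. A Wittig reaction with the stabilised ylide F8, made from PPh3 and dimethyl maleate, in toluene at 90 °C should give the E alkene F9. Triplet-sensitised E-to-Z photoisomerisation (thioxanthone, 405 nm, MeCN), with chromatographic separation and recycling of the E isomer, comes back to the route at 10.

Further compounds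

F1 | step 8 | dimethyl (2R,3R)-3-[2,3,5-tris(benzyloxy)-6-(tert-butoxycarbonyl)phenyl]-6-methoxy-6-(trimethylsilyloxy)-3,6-dihydro-2H-pyran-2,4-dicarboxylate (epimeric cyclic ortho ester) | COC(=O)C1=CC(OC)(O[Si](C)(C)C)O[C@@H](C(=O)OC)[C@@H]1c1c(OCc2ccccc2)c(OCc2ccccc2)cc(OCc2ccccc2)c1C(=O)OC(C)(C)C
F2 | step 8 | dimethyl (2R,3R)-3-[2,3,5-tris(benzyloxy)-6-(tert-butoxycarbonyl)phenyl]-6-oxo-3,6-dihydro-2H-pyran-2,4-dicarboxylate (2,3-trans lactone) | COC(=O)C1=CC(=O)O[C@@H](C(=O)OC)[C@@H]1c1c(OCc2ccccc2)c(OCc2ccccc2)cc(OCc2ccccc2)c1C(=O)OC(C)(C)C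
F3 | step 8 | 3,4,6-tris(benzyloxy)-2-[(2R,3R)-2,4-bis(methoxycarbonyl)-6-oxo-3,6-dihydro-2H-pyran-3-yl]benzoic acid | COC(=O)C1=CC(=O)O[C@@H](C(=O)OC)[C@@H]1c1c(OCc2ccccc2)c(OCc2ccccc2)cc(OCc2ccccc2)c1C(=O)O
F4 | step 8 | pentafluorophenyl 3,4,6-tris(benzyloxy)-2-[(2R,3R)-2,4-bis(methoxycarbonyl)-6-oxo-3,6-dihydro-2H-pyran-3-yl]benzoate | COC(=O)C1=CC(=O)O[C@@H](C(=O)OC)[C@@H]1c1c(OCc2ccccc2)c(OCc2ccccc2)cc(OCc2ccccc2)c1C(=O)Oc1c(F)c(F)c(F)c(F)c1F
F5 | step 8 | (2E)-3-[(1R,2R)-1-{2,3,5-tris(benzyloxy)-6-[(pentafluorophenoxy)carbonyl]phenyl}-2-hydroxy-3-methoxy-3-oxopropyl]-4-methoxy-4-oxobut-2-enoic acid (seco hydroxy acid) | COC(=O)/C(=C/C(=O)O)[C@@H](c1c(OCc2ccccc2)c(OCc2ccccc2)cc(OCc2ccccc2)c1C(=O)Oc1c(F)c(F)c(F)c(F)c1F)[C@@H](O)C(=O)OC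
F6 | step 8 | (2E)-3-[(3R,4R)-5,6,8-tris(benzyloxy)-3-(methoxycarbonyl)-1-oxo-3,4-dihydro-1H-isochromen-4-yl]-4-methoxy-4-oxobut-2-enoic acid (3,4-cis) | COC(=O)/C(=C/C(=O)O)[C@H]1c2c(OCc3ccccc3)c(OCc3ccccc3)cc(OCc3ccccc3)c2C(=O)O[C@H]1C(=O)OC
F7 | step 11 | 2-[(2S,3R)-2,4-bis(methoxycarbonyl)-6-oxo-3,6-dihydro-2H-pyran-3-yl]-3,4,6-trihydroxybenzoic acid | COC(=O)C1=CC(=O)O[C@H](C(=O)OC)[C@@H]1c1c(O)c(O)cc(O)c1C(=O)O
F8 | step 6 | dimethyl 2-(triphenyl-λ5-phosphanylidene)butanedioate | COC(=O)CC(=P(c1ccccc1)(c1ccccc1)c1ccccc1)C(=O)OC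
F9 | step 6 | dimethyl (2E)-2-{[2,3,5-tris(benzyloxy)-6-(tert-butoxycarbonyl)phenyl]methylidene}butanedioate | COC(=O)C/C(C(=O)OC)=C\c1c(OCc2ccccc2)c(OCc2ccccc2)cc(OCc2ccccc2)c1C(=O)OC(C)(C)C
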